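The data were computed for substances that don't exist.

2% of the X charged is read as J in grey at 30.0 min, and from that reading comes a ceiling on the J in larch.

the same everywhere: L 0.0285 M

|  | X | E | temperature | remark | time |
|---|---|---|---|---|---|
| amber | 0.027 M | 1.9 mM | 2 °C | run made earlier |  |
| grey | 0.042 M | 1.9 mM | 52 °C | run made earlier |  |
| larch | 0.019 M | 1.90 mM | 70 °C |  | 50 min |
| ash | 0.019 M | 1.90 mM | 40 °C |  | 50 min |
| elm | 0.019 M | 1.90 mM | 10 °C |  | 50 min |
| oak | 0.019 M | 1.90 mM | −20 °C |  | 50 min |

- amber (time / min: J / %, Z / %): 150: 49, 13; 480: 20, 39; 900: 11, 47; 1200: 4, 50; 1800: 1, 53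
- grey (time / min: J / %, Z / %): 30.0: 2, 30; 60.0: 0, 31; 90.0: 1, 31; 120: 0, 30; 150: 2, 28

(standard deviation of a reading: 2 percentage points)

- the flask with the highest amount of J, in percent of the X charged ("all alike" if they lie within 1.5 percentage points) (larch / ash / elm / oak / all alike)
- final J, as a percentage of the X charged, in larch
- final J, as a percentage of the X charged, in ash
- final J, as a percentage of the X charged, in elm
- final J, as a percentage of the X charged, in oak

With one scatter of 2 percentage points added, the grey reading stands at 4.00% J. That gives 0.107 min⁻¹ as the clearing constant, the pseudo-first-order constant that takes the whole charge, counted as J from the start, down to that J in that time.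

A first, loose ceiling comes from amber, where J falls from 49% to 4% between 150 min and 1200 min. This tail gives 0.00239 min⁻¹, so larch, if it clears no slower than amber, keeps at most 88.8% after 50 min.

Larch is hotter than grey and has less X with the same c_L of 0.0285 M. Grey's constant is therefore taken as the lower limit for larch, and the ceiling drops to 0.468%. The bound from below stays at zero. This bracket is my own reckoning, not the forecast's.

The forecast names elm and gives 0.5% for larch, within 0% to 3%, then 5% for ash, 45% for elm and 11% for oak. Its ground for larch: “larch is finished”. Its larch figure stands just above the bracket.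

The flasks give elm as the highest, with 0% in larch, 4.98% in ash, 57.8% in elm and 2.16% in oak. Larch lies inside the bracket. Elm stands 13 points above the forecast, and oak 8.8 points below it.

    X → J (k = 0.0140 s⁻¹, Ea = 83.0 kJ mol⁻¹)
    2 J → Q (k = 0.0400 L mol⁻¹ s⁻¹, Ea = 60.0 kJ mol⁻¹)
    L + E → D (k = 1.90 L mol⁻¹ s⁻¹, Ea = 53.0 kJ mol⁻¹)
    Z ⇌ G (K = 0.730, k = 1.30 × 10⁻⁴ s⁻¹, Ea = 95.0 kJ mol⁻¹, ΔH = −69.0 kJ mol⁻¹)
    L + J → Z (k = 0.0360 L mol⁻¹ s⁻¹, Ea = 57.0 kJ mol⁻¹)
    (constants at 40 °C)

The neighbouring flask is larch read at 12 min. Grey's 0.107 min⁻¹ caps its J at 27.6%, and it holds 1.30%, with Z at 50.1%. Its own clearing constant is 0.362 min⁻¹, larger than grey's.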